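**Strategy.** Ring B of the target (C5–C6–C7–C8–C9–C10, drimane numbering) is a cyclohexene whose C7=C8 double bond lies opposite the C5–C10 bond. It is therefore disconnected by a retro-[4+2] into the E-dienyl silyl ether 9 (C6=C7–C8=C9, carrying C11) and the acyclic E-enal 6 (C5=C10, carrying C1 as formyl and the quaternary C4 with an acetyl group). One catalytic enantioselective Diels–Alder reaction forms the C5–C6 and C9–C10 bonds and sets C5, C9 and C10, including the trans H-5/CH3-10 and cis C11/C1 relationships. Ring A then closes by aldol condensation (C1–C2), C3 follows by substrate-controlled reduction, and the coumarin and the acetate are attached at the end.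

Key step: step 5

**Remarks before the steps**

- Numbering: drimane numbering is used for the decalin and, by anticipation, for the atoms of 6 and 9 (C1–C10 ring carbons; C11 = OCH2 on C9; C12 = CH3 on C8; C13, C14 = CH3 groups on C4; C15 = CH3 on C10). The target is 3S,5R,9R,10S (3β-OAc, 5α-H, 9β-H with the CH2O group α, 10β-CH3).
- Assumption on the chemistry: the (S)-configured oxazaborolidinium ion is assumed to shield the Si face of the α-carbon of an α-methyl enal bound in the usual formyl C–H···O mode, so that the diene adds to the Re face; if the facial sense is the opposite, the (R)-catalyst is used.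
- Assumption on supply: 1, 2, 5, 7 and 16 (isofraxidin) are taken as commercially available.

**Step 1**
Reactants: 1 4-(2-methylprop-1-en-1-yl)morpholine; 2 acetyl chloride
Product: 4 2,2-dimethyl-3-oxobutanal, via iminium chloride 3 (not isolated)
Conditions: Et2O, 0 °C to reflux (no amine base); then 2 M aq. HCl, rt
Reagents that add atoms: water, O
Why: Stork enamine C-acylation, in which the β-carbon of the isobutyraldehyde enamine attacks acetyl chloride to give an iminium salt with a quaternary, non-enolisable carbon, and aqueous acid then releases the β-keto aldehyde.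

**Step 2**
Reactants: 4 2,2-dimethyl-3-oxobutanal; 5 2-(triphenylphosphoranylidene)propanal
Product: 6 (2E)-2,4,4-trimethyl-5-oxohex-2-enal
Conditions: toluene, 100 °C
Reagents that add atoms: none
Why: Wittig olefination with a formyl-stabilised ylide, which should react only at the aldehyde (the α-quaternary ketone is inert to stabilised ylides) and give the E-configured 2-methyl enal.

**Step 3**
Reactants: 7 (2E)-3-methylpent-2-en-4-yn-1-ol
Product: 8 tert-butyl(dimethyl){[(2E)-3-methylpent-2-en-4-yn-1-yl]oxy}silane
Conditions: TBSCl, imidazole, CH2Cl2, 0 °C to rt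
Reagents that add atoms: tert-butyldimethylsilyl chloride (TBSCl), CC(C)(C)[Si](C)(C)Cl
Why: Standard silylation of a primary allylic alcohol, giving an ether that is inert to the Lewis acid of step 5 and the base of step 6.

**Step 4**
Reactants: 8 tert-butyl(dimethyl){[(2E)-3-methylpent-2-en-4-yn-1-yl]oxy}silane
Product: 9 tert-butyl(dimethyl){[(2E)-3-methylpenta-2,4-dien-1-yl]oxy}silane
Conditions: H2 (1 atm, 1 equiv), Pd/CaCO3 poisoned with Pb(OAc)2, quinoline, hexane, rt
Reagents that add atoms: none
Why: Semi-hydrogenation of the terminal alkyne on the poisoned palladium catalyst should stop at the vinyl group and leave the E trisubstituted double bond untouched, giving the 2E diene.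

**Step 5**
Reactants: 6 (2E)-2,4,4-trimethyl-5-oxohex-2-enal; 9 tert-butyl(dimethyl){[(2E)-3-methylpenta-2,4-dien-1-yl]oxy}silane
Product: 10 (1S,2R,6R)-2-({[tert-butyl(dimethyl)silyl]oxy}methyl)-1,3-dimethyl-6-(2-methyl-3-oxobutan-2-yl)cyclohex-3-ene-1-carbaldehyde
Conditions: (3aS)-1-(2-methylphenyl)-3,3-diphenyltetrahydro-1H,3H-pyrrolo[1,2-c][1,3,2]oxazaborole (20 mol %), HNTf2 (17 mol %), 9 (1.5 equiv), CH2Cl2, −78 to −20 °C
Reagents that add atoms: none
Why: The protonated oxazaborolidine binds the formyl oxygen of 6 (the hindered ketone is not engaged) and lowers the LUMO of the enal, which adds the s-cis diene 9 in a concerted, asynchronous, normal-electron-demand [4+2] cycloaddition; the closest known reaction type is the cationic-oxazaborolidine-catalysed enantioselective Diels–Alder reaction of α-methyl-α,β-unsaturated aldehydes with acyclic dienes. Ring B is closed as a six-membered ring in an intermolecular, suprafacial–suprafacial mode, the C5–C6 bond (enal β-carbon to the unsubstituted diene terminus) leading and the C9–C10 bond following, which leaves the C7=C8 double bond and its methyl group exactly where the target has them. C5 and C10 are set relative to each other by the E geometry of the enal (H-5 trans to CH3-15, the later trans ring fusion), and C9 relative to C10 by the E geometry of the diene together with the endo position of the formyl group (CH2OSi cis to CHO, trans to the angular methyl), an orientation that also keeps the bulky quaternary substituent exo. The absolute configuration (attack on the Re face of the enal α-carbon, giving 1S,2R,6R) is set by the catalyst, whose aryl group should shield the opposite face of the s-trans enal held by B–O coordination and a formyl C–H···O contact. The step needs regioselectivity, which the substrate secures electronically (the 1-substituent of the diene directs its substituted terminus to the α-carbon, the "ortho" adduct) and sterically (the β-carbon next to the quaternary centre can only reach the CH2 terminus). It also needs chemoselectivity for the enal over the ketone and the allylic silyl ether, which the low temperature and the preference of the boron centre for the unhindered aldehyde should provide.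

**Step 6**
Reactants: 10 (1S,2R,6R)-2-({[tert-butyl(dimethyl)silyl]oxy}methyl)-1,3-dimethyl-6-(2-methyl-3-oxobutan-2-yl)cyclohex-3-ene-1-carbaldehyde
Product: 12 (5R,9R,10S)-11-{[tert-butyl(dimethyl)silyl]oxy}drima-1,7-dien-3-one, via aldol adduct 11 (not isolated)
Conditions: KOH, MeOH, rt to 50 °C
Reagents that add atoms: none
Why: Intramolecular aldol condensation, in which the methyl ketone can enolise only towards its CH3 group (C2) and the formyl group (C1) is non-enolisable, so 6-(enolendo)-exo-trig addition and E1cB dehydration should close ring A as the trans-fused Δ1-3-ketone without touching any stereocentre (C5 and C9 are not α to a carbonyl group).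

**Step 7**
Reactants: 12 (5R,9R,10S)-11-{[tert-butyl(dimethyl)silyl]oxy}drima-1,7-dien-3-one
Product: 15 (3S,5R,9R,10S)-drim-7-ene-3,11-diol, via saturated ketone 13 (not isolated), via silyl ether alcohol 14 (not isolated)
Conditions: NiCl2·6H2O (0.3 equiv), NaBH4 (5 equiv), MeOH/THF, −20 °C to rt; then HCl in MeOH to pH 1, rt
Reagents that add atoms: none
Why: Nickel boride formed in the flask should reduce the conjugated disubstituted C1=C2 bond and leave the hindered trisubstituted C7=C8 bond, the excess borohydride then attacks the C3 ketone axially from the α face (anti to the axial 4β- and 10β-methyl groups) to give the equatorial 3β (3S) alcohol by substrate control, and the acidic methanol quench removes the primary silyl ether.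

**Step 8**
Reactants: 15 (3S,5R,9R,10S)-drim-7-ene-3,11-diol; 16 isofraxidin (7-hydroxy-6,8-dimethoxy-2H-chromen-2-one)
Product: 17 7-{[(3S,5R,9R,10S)-3-hydroxydrim-7-en-11-yl]oxy}-6,8-dimethoxy-2H-chromen-2-one
Conditions: PPh3, DIAD, THF, 0 to 40 °C
Reagents that add atoms: none
Why: Mitsunobu etherification, in which the acidic 7-OH of the coumarin displaces the primary C11 alkoxyphosphonium group by SN2, whereas the neopentyl-type secondary 3β-OH next to the gem-dimethyl carbon should not react; no stereocentre is involved.

**Step 9**
Reactants: 17 7-{[(3S,5R,9R,10S)-3-hydroxydrim-7-en-11-yl]oxy}-6,8-dimethoxy-2H-chromen-2-one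
Product: 18 (3S,5R,9R,10S)-11-[(6,8-dimethoxy-2-oxo-2H-chromen-7-yl)oxy]drim-7-en-3-yl acetate
Conditions: Ac2O, pyridine, DMAP (cat.), CH2Cl2, rt
Reagents that add atoms: acetic anhydride, CC(=O)OC(C)=O
Why: DMAP-catalysed acylation of the hindered equatorial 3β-alcohol proceeds with retention at C3, and the coumarin lactone and aryl ethers are stable to these anhydrous, non-nucleophilic conditions.

**Compound list**

1 | 4-(2-methylprop-1-en-1-yl)morpholine | CC(C)=CN1CCOCC1 | starting material
2 | acetyl chloride | CC(=O)Cl | starting material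
3 | 4-(2,2-dimethyl-3-oxobutylidene)morpholin-4-ium chloride | CC(=O)C(C)(C)C=[N+]1CCOCC1.[Cl-] | intermediate
4 | 2,2-dimethyl-3-oxobutanal | CC(=O)C(C)(C)C=O | intermediate
5 | 2-(triphenylphosphoranylidene)propanal | CC(C=O)=P(c1ccccc1)(c1ccccc1)c1ccccc1 | starting material
6 | (2E)-2,4,4-trimethyl-5-oxohex-2-enal | CC(=O)C(C)(C)/C=C(\C)C=O | intermediate
7 | (2E)-3-methylpent-2-en-4-yn-1-ol | C#C/C(C)=C/CO | starting material
8 | tert-butyl(dimethyl){[(2E)-3-methylpent-2-en-4-yn-1-yl]oxy}silane | C#C/C(C)=C/CO[Si](C)(C)C(C)(C)C | intermediate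
9 | tert-butyl(dimethyl){[(2E)-3-methylpenta-2,4-dien-1-yl]oxy}silane | C=C/C(C)=C/CO[Si](C)(C)C(C)(C)C | intermediate
10 | (1S,2R,6R)-2-({[tert-butyl(dimethyl)silyl]oxy}methyl)-1,3-dimethyl-6-(2-methyl-3-oxobutan-2-yl)cyclohex-3-ene-1-carbaldehyde (CH2OSi cis to CHO; CHO trans to the oxobutyl group) | CC(C)(C)[Si](C)(C)OC[C@@H]1C(C)=CC[C@@H](C(C)(C)C(C)=O)[C@]1(C)C=O | intermediate
11 | (5R,9R,10S)-11-{[tert-butyl(dimethyl)silyl]oxy}-1-hydroxydrim-7-en-3-one (aldol adduct; C1 carbinol configuration not defined) | CC(C)(C)[Si](C)(C)OC[C@@H]1C(C)=CC[C@H]2C(C)(C)C(=O)CC(O)[C@]12C | intermediate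
12 | (5R,9R,10S)-11-{[tert-butyl(dimethyl)silyl]oxy}drima-1,7-dien-3-one (5α-H, 9β-H, 10β-CH3; trans-fused) | CC(C)(C)[Si](C)(C)OC[C@@H]1C(C)=CC[C@H]2C(C)(C)C(=O)C=C[C@]12C | intermediate
13 | (5R,9R,10S)-11-{[tert-butyl(dimethyl)silyl]oxy}drim-7-en-3-one | CC(C)(C)[Si](C)(C)OC[C@@H]1C(C)=CC[C@H]2C(C)(C)C(=O)CC[C@]12C | intermediate
14 | (3S,5R,9R,10S)-11-{[tert-butyl(dimethyl)silyl]oxy}drim-7-en-3-ol (3β-OH) | CC(C)(C)[Si](C)(C)OC[C@@H]1C(C)=CC[C@H]2C(C)(C)[C@@H](O)CC[C@]12C | intermediate
15 | (3S,5R,9R,10S)-drim-7-ene-3,11-diol (3β-OH, 5α-H, 9β-H, 10β-CH3) | OC[C@@H]1C(C)=CC[C@H]2C(C)(C)[C@@H](O)CC[C@]12C | intermediate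
16 | isofraxidin (7-hydroxy-6,8-dimethoxy-2H-chromen-2-one) | COc1cc2ccc(=O)oc2c(OC)c1O | starting material
17 | 7-{[(3S,5R,9R,10S)-3-hydroxydrim-7-en-11-yl]oxy}-6,8-dimethoxy-2H-chromen-2-one | COc1cc2ccc(=O)oc2c(OC)c1OC[C@@H]1C(C)=CC[C@H]2C(C)(C)[C@@H](O)CC[C@]12C | intermediate
18 | (3S,5R,9R,10S)-11-[(6,8-dimethoxy-2-oxo-2H-chromen-7-yl)oxy]drim-7-en-3-yl acetate | COc1cc2ccc(=O)oc2c(OC)c1OC[C@@H]1C(C)=CC[C@H]2C(C)(C)[C@@H](OC(C)=O)CC[C@]12C | target

**Totals**

Total step count: 9. Longest linear sequence: 7 steps (steps 3, 4, 5, 6, 7, 8, 9 from 7, or steps 1, 2, 5, 6, 7, 8, 9 from 1).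

**Steps most likely to fail**

1. Step 5. The cycloaddition may be too slow, because the reacting β-carbon of 6 is flanked by a quaternary centre. Diene oligomerisation and erosion of regio-, endo/exo and facial selectivity would then take over. The fallback sets out from 6 and 9 and comes back at 10; it makes the dienophile cationic and the control element covalent. The formyl group of 6 would be condensed with (2R,3R)-butane-2,3-diol (PPTS, benzene, reflux, water separator) to the (4R,5R)-4,5-dimethyl-1,3-dioxolane acetal F1. With catalytic TfOH in CH2Cl2 at −78 °C this acetal opens to an allyl oxocarbenium ion, a far more electrophilic dienophile, which should add 9 in an ionic Diels–Alder reaction with the same orientation and re-close to the acetal. The diastereomeric adducts would be separated, and the one with the ring configuration of 10, the adduct acetal F2, hydrolysed (PPTS, acetone/water, 50 °C) to 10.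

2. Step 8. SN2 displacement at the β-branched C11 by the doubly ortho-substituted phenol may be sluggish, so that the activated alcohol is consumed by hydrazide alkylation or elimination. The fallback sets out from 15 (with 16) and comes back at 17. The primary hydroxyl of 15 would be sulfonylated selectively (MsCl, Et3N, CH2Cl2, −20 °C) to the 11-O-methanesulfonate of diol 15, F3. This would be displaced by the caesium phenoxide of 16 (Cs2CO3, DMF, 70 °C) in a Williamson ether synthesis to give 17.

3. Step 2. Olefination of the α-quaternary aldehyde by the weakly nucleophilic formyl ylide may be slow, allowing deformylation of 4 or a second olefination of the product enal. The fallback sets out from 4 and comes back at 6. Aldehyde 4 would be olefinated with the more nucleophilic ethyl 2-(triphenylphosphoranylidene)propanoate (toluene, 80 °C) to ethyl (2E)-2,4,4-trimethyl-5-oxohex-2-enoate F4. Both carbonyl groups would be reduced with i-Bu2AlH (CH2Cl2, −78 °C) to (2E)-2,4,4-trimethylhex-2-ene-1,5-diol F5, and both carbinols oxidised by Swern oxidation ((COCl)2, DMSO, Et3N, −78 °C) to 6.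

**Further compounds**

F1 | step 5 | (4E)-5-[(4R,5R)-4,5-dimethyl-1,3-dioxolan-2-yl]-3,3-dimethylhex-4-en-2-one | CC(=O)C(C)(C)/C=C(\C)C1O[C@H](C)[C@@H](C)O1
F2 | step 5 | (4R,5R)-4,5-dimethyl-1,3-dioxolane acetal of 10 (ring configuration as in 10) | CC(C)(C)[Si](C)(C)OC[C@@H]1C(C)=CC[C@@H](C(C)(C)C(C)=O)[C@]1(C)C1O[C@H](C)[C@@H](C)O1
F3 | step 8 | (3S,5R,9R,10S)-3-hydroxydrim-7-en-11-yl methanesulfonate | CS(=O)(=O)OC[C@@H]1C(C)=CC[C@H]2C(C)(C)[C@@H](O)CC[C@]12C
F4 | step 2 | ethyl (2E)-2,4,4-trimethyl-5-oxohex-2-enoate | CCOC(=O)/C(C)=C/C(C)(C)C(C)=O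
F5 | step 2 | (2E)-2,4,4-trimethylhex-2-ene-1,5-diol | OC/C(C)=C/C(C)(C)C(C)O
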